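The pyran ring is disconnected at O1–C2, C2–C3 and C4–C(naphthyl). C2 lies at the aldehyde oxidation level between O1 and C3, and C4 is a benzylic ring carbon whose cation is stabilised by O1 through C8a–C4a, so one acid-catalysed cascade can join a 2-vinylresorcinol unit, acetaldehyde and 1,8-dimethoxynaphthalene, closing the pyran ring and setting C2 and C4. The precursor is 2-vinylresorcinol with a tosyl group on the spectator oxygen (the future C5–O): only one phenol can condense with the aldehyde, and neither the substrate nor the product benzene ring competes with the naphthalene as Friedel–Crafts partner. Hydrolysis of the sulfonate completes the synthesis.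

Key step: step 3

Remark: the target is (2R,4S), with the C2 methyl and C4 aryl groups trans; the sense of induction of a confined acid in this cyclisation cannot be assigned in advance, so the catalyst antipode that leads to (2R) is to be fixed in the first experiments, and 1,8-dimethoxynaphthalene is taken as purchasable.

Step 1
Reactants: 1 2,6-dihydroxybenzaldehyde
Product: 2 2-formyl-3-hydroxyphenyl 4-methylbenzenesulfonate
Conditions: TsCl (1.0 equiv), Et3N (1.1 equiv), CH2Cl2, 0 °C → rt
Reagents that add atoms: p-toluenesulfonyl chloride, Cc1ccc(cc1)S(=O)(=O)Cl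
Why: O-sulfonylation of a phenol; with one equivalent each of TsCl and base the second hydroxyl, which stays hydrogen-bonded to the formyl oxygen and is no longer deprotonated, should react much more slowly, favouring the mono-tosylate.

Step 2
Reactants: 2 2-formyl-3-hydroxyphenyl 4-methylbenzenesulfonate
Product: 3 3-hydroxy-2-vinylphenyl 4-methylbenzenesulfonate (mono-O-tosyl 2-vinylresorcinol)
Conditions: MePPh3Br (2.4 equiv), NaHMDS (2.3 equiv), THF, 0 °C; then 2, 0 °C → rt; aq NH4Cl
Reagents that add atoms: methyltriphenylphosphonium bromide, C[P+](c1ccccc1)(c1ccccc1)c1ccccc1.[Br-]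
Why: Wittig methylenation; salicylaldehydes are converted into 2-vinylphenols by an excess of the non-stabilised ylide (one equivalent acts as base for the phenol), and an aryl tosylate without α-hydrogens should tolerate the ylide at or below room temperature.

Step 3
Reactants: 3 3-hydroxy-2-vinylphenyl 4-methylbenzenesulfonate, 4 acetaldehyde, 5 1,8-dimethoxynaphthalene
Product: 8 (2R,4S)-4-(4,5-dimethoxynaphthalen-1-yl)-2-methylchroman-5-yl 4-methylbenzenesulfonate, via oxocarbenium ion 6 (not isolated), via chromanyl cation 7 (not isolated)
Conditions: chiral confined imidodiphosphorimidate (IDPi) Brønsted acid (5 mol%), 5 (3 equiv), 5 Å MS, CHCl3, −40 °C; 3 + MeCHO (1.5 equiv) added over 12 h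
Reagents that add atoms: none
Why: Proposed new method: the free phenol of 3 and acetaldehyde form a hemiacetal (O1–C2) that the acid ionises to the aryloxy oxocarbenium ion 6 inside the chiral anion pocket, the vinyl terminus attacks its carbon (C2–C3) in a closure that is formally the 6π-electrocyclisation of a 2-oxoniatriene, and the O1-stabilised benzylic cation 7 is captured at C4 by the position of 5 para to a methoxy group, after which proton loss returns the catalyst. The closest known reactions are Prins cyclisation/Friedel–Crafts sequences that give 4-aryltetrahydropyrans from homoallylic alcohols, aldehydes and arenes, confined-acid-catalysed asymmetric Prins cyclisations, and the acid-mediated trans-selective arylation of 2-substituted chroman-4-yl cations. The pyran ring closes in the 6-endo-trig mode on the styrene. C2 is set by the catalyst, which selects the face of 6 that the alkene attacks, and C4 is set by the substrate, because 5 adds pseudoaxially to the envelope cation 7 on the face opposite the pseudoequatorial C2 methyl group, giving the 2,4-trans (2R,4S) product. The step needs the naphthalene and not a benzene ring of 3 or 8 to end the cascade, and cyclisation to outrun protonation of the styrene: the tosyloxy group removes the resorcinol-type activation of those rings and lowers the basicity of the alkene, and the bulk of 7 directs attack to the unhindered para position of 5. Slow addition keeps free aldehyde and styrene low, which should limit condensation of acetaldehyde with 5 and acid-induced oligomerisation.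

Step 4
Reactants: 8 (2R,4S)-4-(4,5-dimethoxynaphthalen-1-yl)-2-methylchroman-5-yl 4-methylbenzenesulfonate
Product: 9 Cladonaphchrom A, (2R,4S)-4-(4,5-dimethoxynaphthalen-1-yl)-2-methylchroman-5-ol
Conditions: KOH (5 equiv), 1,4-dioxane/H2O, 80 °C, Ar; then aq HCl
Reagents that add atoms: none
Why: Alkaline hydrolysis of an aryl sulfonate by attack of hydroxide at sulfur; the aryl methyl ethers, the chroman ether and both stereocentres (no acidic C–H at C2 or C4) should be untouched by aqueous base.

Compound list
1 | 2,6-dihydroxybenzaldehyde | O=Cc1c(O)cccc1O | starting material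
2 | 2-formyl-3-hydroxyphenyl 4-methylbenzenesulfonate | O=Cc1c(O)cccc1OS(=O)(=O)c1ccc(C)cc1 | intermediate
3 | 3-hydroxy-2-vinylphenyl 4-methylbenzenesulfonate | C=Cc1c(O)cccc1OS(=O)(=O)c1ccc(C)cc1 | intermediate
4 | acetaldehyde | CC=O | starting material
5 | 1,8-dimethoxynaphthalene | COc1cccc2cccc(OC)c12 | starting material
6 | ethylidene[3-(tosyloxy)-2-vinylphenyl]oxonium (oxocarbenium ion, paired with the catalyst anion) | CC=[O+]c1cccc(OS(=O)(=O)c2ccc(C)cc2)c1C=C | intermediate
7 | (2R)-2-methyl-5-(tosyloxy)chroman-4-ylium (chromanyl cation, paired with the catalyst anion) | C[C@@H]1C[CH+]c2c(OS(=O)(=O)c3ccc(C)cc3)cccc2O1 | intermediate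
8 | (2R,4S)-4-(4,5-dimethoxynaphthalen-1-yl)-2-methylchroman-5-yl 4-methylbenzenesulfonate | COc1cccc2c([C@@H]3C[C@@H](C)Oc4cccc(OS(=O)(=O)c5ccc(C)cc5)c43)ccc(OC)c12 | intermediate
9 | Cladonaphchrom A, (2R,4S)-4-(4,5-dimethoxynaphthalen-1-yl)-2-methylchroman-5-ol | COc1cccc2c([C@@H]3C[C@@H](C)Oc4cccc(O)c43)ccc(OC)c12 | target

Total step count: 4
Longest linear sequence: 4 steps (1 → 2 → 3 → 8 → 9); 4 and 5 enter at step 3.

Steps most likely to fail

Step 3. The cascade may fail through condensation of acetaldehyde with the electron-rich naphthalene, through acid-induced oligomerisation of the styrene, or through poor facial selection at the oxocarbenium stage. The fallback makes the same three bonds one at a time with known reactions and takes C2 from the chiral pool. It sets out from 3. Mitsunobu etherification with (S)-but-3-en-2-ol (PPh3, DIAD, THF, 0 °C → rt, inversion) should give (R)-3-(but-3-en-2-yloxy)-2-vinylphenyl 4-methylbenzenesulfonate F1. Ring-closing metathesis (second-generation Ru alkylidene catalyst, CH2Cl2, 40 °C) should then give (R)-2-methyl-2H-chromen-5-yl 4-methylbenzenesulfonate F2. Protonation of F2 at C3 (TfOH cat. or BF3·OEt2, CH2Cl2, −40 °C) in the presence of 5 should regenerate cation 7 from enantiopure material, and trans-selective Friedel–Crafts capture brings the sequence back to the route at 8.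

Step 2. The excess ylide may attack the sulfonate sulfur, or the olefination may stall at the deactivated phenoxide–aldehyde. The fallback installs the vinyl group before any sulfonate is present and sets out from 1. Silylation (TBSCl, imidazole, DMF) should give 2,6-bis(tert-butyldimethylsilyloxy)benzaldehyde F3. Wittig methylenation (Ph3P=CH2, THF, 0 °C) should give 2,6-bis(tert-butyldimethylsilyloxy)styrene F4. Buffered desilylation (TBAF, AcOH, THF, 0 °C) should give 2-vinylresorcinol F5. Mono-tosylation of this symmetric diol (TsCl 1.0 equiv, Et3N 1.0 equiv, CH2Cl2, −20 °C, unreacted diol recycled) returns to the route at 3.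

Step 1. Over-sulfonylation next to incomplete conversion may leave a mixture of diol, mono- and bis-tosylate. The fallback moves the differentiation from the sulfonylation to a cleavage step and sets out from 1. Exhaustive tosylation (TsCl 2.5 equiv, Et3N, DMAP cat., CH2Cl2) should give 2-formyl-1,3-phenylene bis(4-methylbenzenesulfonate) F6. Controlled hydrolysis (LiOH 2 equiv, THF/H2O, 0 °C) should then stop after one sulfonate, because the phenoxide released in the first cleavage makes the second leaving group a far more basic dianion. This returns to the route at 2.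

Further compounds
F1 | step 3 | (R)-3-(but-3-en-2-yloxy)-2-vinylphenyl 4-methylbenzenesulfonate | C=C[C@@H](C)Oc1cccc(OS(=O)(=O)c2ccc(C)cc2)c1C=C
F2 | step 3 | (R)-2-methyl-2H-chromen-5-yl 4-methylbenzenesulfonate | C[C@@H]1C=Cc2c(OS(=O)(=O)c3ccc(C)cc3)cccc2O1
F3 | step 2 | 2,6-bis(tert-butyldimethylsilyloxy)benzaldehyde | CC(C)(C)[Si](C)(C)Oc1cccc(O[Si](C)(C)C(C)(C)C)c1C=O
F4 | step 2 | 2,6-bis(tert-butyldimethylsilyloxy)styrene | C=Cc1c(O[Si](C)(C)C(C)(C)C)cccc1O[Si](C)(C)C(C)(C)C
F5 | step 2 | 2-vinylresorcinol (2-ethenylbenzene-1,3-diol) | C=Cc1c(O)cccc1O
F6 | step 1 | 2-formyl-1,3-phenylene bis(4-methylbenzenesulfonate) | O=Cc1c(OS(=O)(=O)c2ccc(C)cc2)cccc1OS(=O)(=O)c1ccc(C)cc1
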